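**Retrosynthetic overview**

1. Target 23 ⇐ desilylation of 22 ⇐ intramolecular Diels–Alder reaction of silyl dienol ether 21 (made in the flask from ene-dione 20); it forms C1–C2 and C5–C14 and so closes ring A (cyclohexene) and ring B (cycloheptenone) together.
2. Enabling feature: ring A is a cyclic β-keto ester enol whose C3=C4 bond lies between C2H2 and C5H, exactly where a 2-oxy-diene C2=C3–C4=C5 leaves its π-bond. C14=C1 is the γ,δ-bond of the α-alkylidene γ-lactone (ring D), tied to C5 through C6(=O)–C7–C11–C12=C13. The C3–O and C6=O oxygens sit 1,4 across C4=C5, as in an oxidised 2-methylfuran-3-carboxylate.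
3. 20 ⇐ singlet-oxygen unmasking of furan 17 ⇐ aldol/elimination of lactone 11 with dienal 14.
4. 11 ⇐ Ueno–Stork radical cyclisation (ring D; C7 and C11) ⇐ MeMgBr addition (C8) ⇐ Suzuki coupling of iodoenone 4 with furyl boronate 2; ring C and C10 come from (R)-4-silyloxycyclopentenone 3.
5. Ring order: C (starting material) → D (step 7) → A and B (step 14).

Key step: step 14

Remark on locants (cembrane-type, used throughout): C1 = ring-A CH bearing isopropenyl, C2 = ring-A CH2, C3 = enol carbon, C4 = ester-bearing carbon, C5 = A/B-fusion CH next to ketone C6, C7 = B/C-fusion CH, C8 = carbinol carbon, C9 = CH2, C10 = O–CH, C11 = central CH, C12 = lactone α-carbon, C13 = vinyl CH, C14 = A/B-fusion CH.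

Assumption: the enol drawn in the target is taken as the stable, hydrogen-bonded tautomer of the β-keto ester, so the form released on desilylation is the target.

**Route**

Step 1
Reactants: 1 methyl 2-methylfuran-3-carboxylate
Product: 2 methyl 2-methyl-5-(4,4,5,5-tetramethyl-1,3,2-dioxaborolan-2-yl)furan-3-carboxylate
Conditions: [Ir(OMe)(cod)]2 (1.5 mol %), dtbpy (3 mol %), B2pin2 (1.0 equiv), THF, 50 °C
Reagents that add atoms: bis(pinacolato)diboron, CC1(C)OB(OC1(C)C)B1OC(C)(C)C(C)(C)O1
Why: Iridium-catalysed C–H borylation of a furan goes to the free α-position (C5), the β-C–H being shielded by the neighbouring ester.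

Step 2
Reactants: 3 (4R)-4-[(tert-butyldimethylsilyl)oxy]cyclopent-2-en-1-one
Product: 4 (4R)-4-[(tert-butyldimethylsilyl)oxy]-2-iodocyclopent-2-en-1-one
Conditions: I2, pyridine, CH2Cl2, 0 °C to rt
Reagents that add atoms: iodine, II
Why: Johnson α-iodination of a cyclic enone (pyridine conjugate addition, iodination, elimination) leaves the silyloxy stereocentre untouched.

Step 3
Reactants: 4 (4R)-4-[(tert-butyldimethylsilyl)oxy]-2-iodocyclopent-2-en-1-one; 2 furyl pinacol boronate
Product: 5 methyl 5-[(3R)-3-[(tert-butyldimethylsilyl)oxy]-5-oxocyclopent-1-en-1-yl]-2-methylfuran-3-carboxylate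
Conditions: Pd(dppf)Cl2 (5 mol %), K3PO4, THF/H2O, 40 °C
Reagents that add atoms: none
Why: Suzuki–Miyaura coupling of an α-iodoenone with a heteroaryl boronate under mild base should join the furan carbon (future C6) to C7 without β-elimination of the silyloxy group.

Step 4
Reactants: 5 furyl enone
Product: 6 methyl 5-[(3R,5S)-3-[(tert-butyldimethylsilyl)oxy]-5-hydroxy-5-methylcyclopent-1-en-1-yl]-2-methylfuran-3-carboxylate (OH cis to OTBS)
Conditions: MeMgBr (1.2 equiv), THF, −78 °C; aq. NH4Cl
Reagents that add atoms: methylmagnesium bromide, C[Mg]Br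
Why: Grignard 1,2-addition to the ring ketone outruns attack on the furoate ester at −78 °C, and the methyl group should enter anti to the 4-silyloxy group of the flat cyclopentenone, which sets C8 with OH cis to the C10 oxygen.

Step 5
Reactants: 6 silyl ether
Product: 7 methyl 5-[(3R,5S)-3,5-dihydroxy-5-methylcyclopent-1-en-1-yl]-2-methylfuran-3-carboxylate (cis-diol)
Conditions: TBAF, THF, 0 °C
Reagents that add atoms: none
Why: Fluoride desilylation frees the secondary allylic alcohol under basic conditions that spare the acid-sensitive tertiary allylic alcohol.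

Step 6
Reactants: 7 cis-diol
Product: 8 methyl 5-[(3R,5S)-3-(2-bromo-1-ethoxyethoxy)-5-hydroxy-5-methylcyclopent-1-en-1-yl]-2-methylfuran-3-carboxylate (both acetal epimers)
Conditions: ethyl vinyl ether (5 equiv), NBS (1.1 equiv), CH2Cl2, −40 to 0 °C
Reagents that add atoms: ethyl vinyl ether, C=COCC; N-bromosuccinimide, O=C1CCC(=O)N1Br
Why: Ueno–Stork bromoacetalisation, in which the secondary alcohol traps the bromo-oxocarbenium ion from ethyl vinyl ether far faster than the hindered tertiary alcohol; the acetal epimers converge in step 8.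

Step 7
Reactants: 8 bromoacetal
Product: 9 methyl 5-[(3aS,4R,5S,6aR)-2-ethoxy-5-hydroxy-5-methylhexahydro-2H-cyclopenta[b]furan-4-yl]-2-methylfuran-3-carboxylate (both C2 epimers; ring oxygen, ring CH2, furyl and OH all on one face)
Conditions: Bu3SnH (1.3 equiv, slow addition), AIBN (10 mol %), PhH (0.01 M), 80 °C
Reagents that add atoms: none
Why: Ueno–Stork 5-exo-trig radical cyclisation, in which the O-tether forces the cis ring fusion at C11 and the furan-stabilised C7 radical should take hydrogen from the stannane on the convex face, anti to the new ring, which places the furyl group cis to the new ring and to the C8 hydroxyl.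

Step 8
Reactants: 9 bicyclic ethyl acetal
Product: 10 methyl 5-[(3aS,4R,5S,6aR)-5-hydroxy-5-methyl-2-oxohexahydro-2H-cyclopenta[b]furan-4-yl]-2-methylfuran-3-carboxylate
Conditions: CrO3, H2SO4, acetone/H2O, 0 °C
Reagents that add atoms: water, O
Why: Jones oxidation hydrolyses the acetal to the lactol and oxidises it to the γ-lactone in one flask; the tertiary alcohol cannot be oxidised and the ester-deactivated furan is expected to survive a short exposure.

Step 9
Reactants: 10 hydroxy lactone
Product: 11 methyl 2-methyl-5-[(3aS,4S,5S,6aR)-5-methyl-2-oxo-5-[(triethylsilyl)oxy]hexahydro-2H-cyclopenta[b]furan-4-yl]furan-3-carboxylate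
Conditions: TESOTf, 2,6-lutidine, CH2Cl2, −78 to 0 °C
Reagents that add atoms: triethylsilyl trifluoromethanesulfonate, CC[Si](CC)(CC)OS(=O)(=O)C(F)(F)F
Why: Silyl triflate silylation of the tertiary alcohol blocks its later oxa-Michael addition to the ene-dione and gives a group that fluoride removes at the end.

Step 10
Reactants: 12 methacrolein; 13 (triphenylphosphoranylidene)acetaldehyde
Product: 14 (2E)-4-methylpenta-2,4-dienal
Conditions: methacrolein (3 equiv), PhH, 70 °C
Reagents that add atoms: none
Why: Wittig reaction of the stabilised formylmethylene ylide is E-selective, and excess methacrolein suppresses a second homologation.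

Step 11
Reactants: 11 TES lactone; 14 (2E)-4-methylpenta-2,4-dienal
Product: 15 3-[(2E)-1-hydroxy-4-methylpenta-2,4-dien-1-yl] derivative of lactone 11 (epimers at the two new centres, ring configurations as in 11)
Conditions: LDA (1.1 equiv), THF, −78 °C; then 14; aq. NH4Cl
Reagents that add atoms: none
Why: Aldol addition of the lactone lithium enolate to the enal goes 1,2 at −78 °C, and the two new stereocentres are removed in step 12, so the mixture is carried on.

Step 12
Reactants: 15 aldol adduct
Product: 17 methyl 2-methyl-5-[(3E,3aR,4S,5S,6aR)-5-methyl-3-[(2E)-4-methylpenta-2,4-dien-1-ylidene]-2-oxo-5-[(triethylsilyl)oxy]hexahydro-2H-cyclopenta[b]furan-4-yl]furan-3-carboxylate, via allylic mesylate 16 (not isolated)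
Conditions: MsCl, Et3N, CH2Cl2, 0 °C; then DBU, rt
Reagents that add atoms: none
Why: Mesylation followed by E1cB elimination should give the thermodynamically preferred (E)-alkylidene lactone, with the dienyl chain anti to the lactone carbonyl and syn to C11 as ring B requires.

Step 13
Reactants: 17 furyl trienyl lactone
Product: 20 methyl (2Z)-2-acetyl-4-[(3E,3aR,4R,5S,6aR)-5-methyl-3-[(2E)-4-methylpenta-2,4-dien-1-ylidene]-2-oxo-5-[(triethylsilyl)oxy]hexahydro-2H-cyclopenta[b]furan-4-yl]-4-oxobut-2-enoate (the two ketones trans), via furan endoperoxide 18 (not isolated), via cis-ene-dione 19 (not isolated)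
Conditions: O2, tetraphenylporphyrin (1 mol %), white LED, CH2Cl2, −78 °C; Me2S, −78 °C to rt; then I2 (5 mol %), CH2Cl2, rt, ambient light
Reagents that add atoms: oxygen, O=O
Why: Dye-sensitised [4+2] addition of singlet oxygen to the furan and reduction of the endoperoxide by Me2S gives the cis-ene-dione, every other C=C being part of the electron-poor lactone-conjugated triene and so slower towards electrophilic singlet oxygen; iodine-catalysed equilibration is then expected to favour the isomer with the C6 acyl group cis to the ester, the geometry needed in step 14.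

Step 14
Reactants: 20 ene-dione triene
Product: 22 3-O-TBS enol ether 8-O-TES ether of the target (1R,5S,7R,8S,10R,11R,14S), via silyl dienol ether 21 (not isolated)
Conditions: TBSOTf (1.5 equiv), Et3N (3 equiv), CH2Cl2, −78 to 0 °C; pentane, filtration, concentration; then toluene (0.005 M), BHT, 110 °C
Reagents that add atoms: tert-butyldimethylsilyl trifluoromethanesulfonate, CC(C)(C)[Si](C)(C)OS(=O)(=O)C(F)(F)F
Why: Soft enolisation of the methyl ketone (C2H3–C3=O, the only unhindered enolisable site) gives the push–pull diene C2=C3(OTBS)–C4(CO2Me)=C5, which on heating should add suprafacially across the tethered (E)-C14=C1 bond in a concerted, asynchronous [4+2] (nucleophilic C2 to C1, the δ-carbon of the lactone-conjugated triene; C5 to C14), the closest known reaction type being the type-1 intramolecular Diels–Alder reaction of 2-silyloxy-3-alkoxycarbonyl dienes with a five-atom tether. Ring A closes as the six-membered cycloadduct ring and keeps its π-bond at C3=C4 as the silyl enol ether of the β-keto ester, while ring B closes in the fused mode as the seven-membered tether ring (C5–C6–C7–C11–C12=C13–C14) through the C5–C14 bond. C1 is fixed relative to C14 by the E geometry of the dienophile (H1/H14 trans), and C14 by the face of attack: allylic strain with C11 holds the C12=C13–C14=C1 unit s-trans, and the diene, anchored at C7 on the concave face of the bicyclic lactone, can reach only that face (H14 syn to H11). C5 is set by the endo transition state, in which the alkylidene lactone lies under the diene and the C6 acyl group occupies the outside position of the diene terminus, giving the cis A/B fusion with H5 syn to H7 and H14; this centre stays adjustable by enolisation towards C6. The step needs site selectivity among the possible diene/alkene pairings, and substitution and polarity secure it: the wanted pairing is the only one that joins four hydrogen-bearing carbons, whereas addition to the lactone alkylidene C12=C13, or use of C4=C5 as the 2π partner by the isopropenyl-diene, would each create a quaternary carbon (C12 or C4). The diene-terminus geometry that lets the tether span C5 and C7 is the one installed by the iodine equilibration of step 13.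

Step 15
Reactants: 22 bis-silyl cycloadduct
Product: 23 target CNP0268969.1
Conditions: HF·pyridine, pyridine, THF, 0 °C to rt
Reagents that add atoms: none
Why: Fluoride cleaves the silyl enol ether (releasing the hydrogen-bonded enol of the β-keto ester) and the tertiary TES ether under buffered, non-basic conditions that avoid retro-aldol or β-elimination of the β-hydroxy ketone and touch no stereocentre.

**Compound list**

1 | methyl 2-methylfuran-3-carboxylate | Cc1occc1C(=O)OC | starting material
2 | methyl 2-methyl-5-(4,4,5,5-tetramethyl-1,3,2-dioxaborolan-2-yl)furan-3-carboxylate | Cc1oc(B2OC(C)(C)C(C)(C)O2)cc1C(=O)OC | intermediate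
3 | (4R)-4-[(tert-butyldimethylsilyl)oxy]cyclopent-2-en-1-one | O=C1C=C[C@H](O[Si](C)(C)C(C)(C)C)C1 | starting material
4 | (4R)-4-[(tert-butyldimethylsilyl)oxy]-2-iodocyclopent-2-en-1-one | O=C1C(I)=C[C@H](O[Si](C)(C)C(C)(C)C)C1 | intermediate
5 | methyl 5-[(3R)-3-[(tert-butyldimethylsilyl)oxy]-5-oxocyclopent-1-en-1-yl]-2-methylfuran-3-carboxylate | O=C1C(c2cc(C(=O)OC)c(C)o2)=C[C@H](O[Si](C)(C)C(C)(C)C)C1 | intermediate
6 | methyl 5-[(3R,5S)-3-[(tert-butyldimethylsilyl)oxy]-5-hydroxy-5-methylcyclopent-1-en-1-yl]-2-methylfuran-3-carboxylate | Cc1oc(cc1C(=O)OC)C2=C[C@H](O[Si](C)(C)C(C)(C)C)C[C@]2(C)O | intermediate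
7 | methyl 5-[(3R,5S)-3,5-dihydroxy-5-methylcyclopent-1-en-1-yl]-2-methylfuran-3-carboxylate | Cc1oc(cc1C(=O)OC)C2=C[C@H](O)C[C@]2(C)O | intermediate
8 | methyl 5-[(3R,5S)-3-(2-bromo-1-ethoxyethoxy)-5-hydroxy-5-methylcyclopent-1-en-1-yl]-2-methylfuran-3-carboxylate (acetal epimers) | Cc1oc(cc1C(=O)OC)C2=C[C@H](OC(CBr)OCC)C[C@]2(C)O | intermediate
9 | methyl 5-[(3aS,4R,5S,6aR)-2-ethoxy-5-hydroxy-5-methylhexahydro-2H-cyclopenta[b]furan-4-yl]-2-methylfuran-3-carboxylate (C2 epimers) | Cc1oc(cc1C(=O)OC)[C@@H]2[C@@H]3CC(OCC)O[C@@H]3C[C@]2(C)O | intermediate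
10 | methyl 5-[(3aS,4R,5S,6aR)-5-hydroxy-5-methyl-2-oxohexahydro-2H-cyclopenta[b]furan-4-yl]-2-methylfuran-3-carboxylate | Cc1oc(cc1C(=O)OC)[C@@H]2[C@@H]3CC(=O)O[C@@H]3C[C@]2(C)O | intermediate
11 | methyl 2-methyl-5-[(3aS,4S,5S,6aR)-5-methyl-2-oxo-5-[(triethylsilyl)oxy]hexahydro-2H-cyclopenta[b]furan-4-yl]furan-3-carboxylate | Cc1oc(cc1C(=O)OC)[C@@H]2[C@@H]3CC(=O)O[C@@H]3C[C@]2(C)O[Si](CC)(CC)CC | intermediate
12 | methacrolein | CC(=C)C=O | starting material
13 | (triphenylphosphoranylidene)acetaldehyde | O=CC=P(c1ccccc1)(c1ccccc1)c1ccccc1 | starting material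
14 | (2E)-4-methylpenta-2,4-dienal | CC(=C)/C=C/C=O | intermediate
15 | 3-[(2E)-1-hydroxy-4-methylpenta-2,4-dien-1-yl] derivative of lactone 11 (epimers at the two new centres) | Cc1oc(cc1C(=O)OC)[C@@H]2[C@@H]3C(C(O)/C=C/C(C)=C)C(=O)O[C@@H]3C[C@]2(C)O[Si](CC)(CC)CC | intermediate
16 | methanesulfonate of 15 | Cc1oc(cc1C(=O)OC)[C@@H]2[C@@H]3C(C(OS(C)(=O)=O)/C=C/C(C)=C)C(=O)O[C@@H]3C[C@]2(C)O[Si](CC)(CC)CC | intermediate
17 | methyl 2-methyl-5-[(3E,3aR,4S,5S,6aR)-5-methyl-3-[(2E)-4-methylpenta-2,4-dien-1-ylidene]-2-oxo-5-[(triethylsilyl)oxy]hexahydro-2H-cyclopenta[b]furan-4-yl]furan-3-carboxylate | Cc1oc(cc1C(=O)OC)[C@@H]2[C@@H]3/C(=C\C=C\C(C)=C)C(=O)O[C@@H]3C[C@]2(C)O[Si](CC)(CC)CC | intermediate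
18 | 2,5-endoperoxide (2,3,7-trioxabicyclo[2.2.1]hept-5-ene) of the furan ring of 17 (bridgehead epimers) | CC12OOC(O1)(C=C2C(=O)OC)[C@@H]3[C@@H]4/C(=C\C=C\C(C)=C)C(=O)O[C@@H]4C[C@]3(C)O[Si](CC)(CC)CC | intermediate
19 | methyl (2E)-2-acetyl-4-[(3E,3aR,4R,5S,6aR)-bicyclic lactone-4-yl as in 20]-4-oxobut-2-enoate (the two ketones cis) | CC(=O)/C(C(=O)OC)=C\C(=O)[C@@H]3[C@@H]4/C(=C\C=C\C(C)=C)C(=O)O[C@@H]4C[C@]3(C)O[Si](CC)(CC)CC | intermediate
20 | methyl (2Z)-2-acetyl-4-[(3E,3aR,4R,5S,6aR)-5-methyl-3-[(2E)-4-methylpenta-2,4-dien-1-ylidene]-2-oxo-5-[(triethylsilyl)oxy]hexahydro-2H-cyclopenta[b]furan-4-yl]-4-oxobut-2-enoate (the two ketones trans) | CC(=O)/C(C(=O)OC)=C/C(=O)[C@@H]3[C@@H]4/C(=C\C=C\C(C)=C)C(=O)O[C@@H]4C[C@]3(C)O[Si](CC)(CC)CC | intermediate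
21 | methyl (2Z)-2-[1-[(tert-butyldimethylsilyl)oxy]ethenyl]-4-oxobut-2-enoate analogue of 20 (silyl dienol ether) | C=C(O[Si](C)(C)C(C)(C)C)/C(C(=O)OC)=C/C(=O)[C@@H]3[C@@H]4/C(=C\C=C\C(C)=C)C(=O)O[C@@H]4C[C@]3(C)O[Si](CC)(CC)CC | intermediate
22 | 3-O-(tert-butyldimethylsilyl) enol ether 8-O-triethylsilyl ether of the target, (1R,5S,7R,8S,10R,11R,14S) | C=C(C)[C@@H]1CC(O[Si](C)(C)C(C)(C)C)=C(C(=O)OC)[C@H]2C(=O)[C@@H]3[C@@H]4C(=C[C@H]21)C(=O)O[C@@H]4C[C@]3(C)O[Si](CC)(CC)CC | intermediate
23 | target CNP0268969.1, (1R,5S,7R,8S,10R,11R,14S) tetracyclic enol β-keto ester lactone | C=C(C)[C@@H]1CC(O)=C(C(=O)OC)[C@H]2C(=O)[C@@H]3[C@@H]4C(=C[C@H]21)C(=O)O[C@@H]4C[C@]3(C)O | target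

**Step count and risks**

Total step count: 15. Longest linear sequence: 13 steps (3 → 23; steps 2–9 and 11–15).

Steps most likely to fail:

Step 13. Singlet oxygen may be consumed by the triene ([4+2] at the isopropenyl-diene end or ene reaction) in competition with the ester-deactivated furan, or the ene-trione may degrade during the iodine equilibration. The fallback changes the order of events and the olefination type. It sets out from 11, which is phosphorylated at the lactone α-carbon (LDA, ClP(O)(OEt)2, then a second equivalent of LDA for the 1,3-phosphoryl shift of the enol phosphate) to give the α-(diethoxyphosphoryl) lactone F1. F1 contains no alkene other than the furan and is photo-oxygenated, reduced and equilibrated as in step 13 to the phosphono ene-dione F2. A Horner–Wadsworth–Emmons reaction of F2 with dienal 14 under Masamune–Roush conditions (LiCl, iPr2NEt, MeCN) then installs the (E)-alkylidene and comes back to the route at 20.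

Step 14. The silyl dienol ether may add to the wrong 2π partner (the lactone alkylidene C12=C13, closing a five-membered ring), may itself serve as the 2π partner at C4=C5 for the isopropenyl-diene, or may react through the exo orientation and give the trans A/B fusion. The fallback makes the same two ring-A bonds intermolecularly and closes ring B afterwards by olefination. It sets out from 11 by way of the α-(diethoxyphosphoryl) lactone F1 and the phosphono ene-dione F2 described above. F2 is converted with TBSOTf/Et3N into the phosphono silyl dienol ether F3. F3 undergoes an intermolecular endo Diels–Alder reaction with dienal 14 at its formyl-activated C=C (ortho/para regiochemistry, face controlled by a chiral oxazaborolidinium Lewis acid) to give the cyclohexene carbaldehyde F4. An intramolecular Horner–Wadsworth–Emmons reaction of F4 (LiCl, DBU, MeCN, high dilution) closes the seven-membered ring at C12=C13 and comes back to the route at 22.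

Step 8. Chromic acid may open the furan oxidatively, or the strong acid may ionise the tertiary alcohol, before the acetal is consumed. The fallback separates hydrolysis from a neutral oxidation. It sets out from 9, which is hydrolysed with PPTS in aqueous acetone to the lactol F5. F5 is oxidised with Fétizon's reagent (Ag2CO3 on Celite, toluene, reflux), an oxidant inert to furans and tertiary alcohols, and comes back to the route at 10.

Further compounds
F1 | step 13 | α-(diethoxyphosphoryl) derivative of lactone 11 (P on the lactone α-carbon, both epimers, ring configurations as in 11) | Cc1oc(cc1C(=O)OC)[C@@H]2[C@@H]3C(P(=O)(OCC)OCC)C(=O)O[C@@H]3C[C@]2(C)O[Si](CC)(CC)CC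
F2 | step 13 | phosphono ene-dione: methyl (2Z)-2-acetyl-4-oxobut-2-enoate carrying the α-(diethoxyphosphoryl) bicyclic lactone of F1 at C4 (the two ketones trans) | CC(=O)/C(C(=O)OC)=C/C(=O)[C@@H]2[C@@H]3C(P(=O)(OCC)OCC)C(=O)O[C@@H]3C[C@]2(C)O[Si](CC)(CC)CC
F3 | step 14 | phosphono silyl dienol ether (TBS enol ether of the acetyl group of F2) | C=C(O[Si](C)(C)C(C)(C)C)/C(C(=O)OC)=C/C(=O)[C@@H]2[C@@H]3C(P(=O)(OCC)OCC)C(=O)O[C@@H]3C[C@]2(C)O[Si](CC)(CC)CC
F4 | step 14 | cyclohexene carbaldehyde: ring A with C1, C5 and C14 as in 22, formyl group on C14, acyl link from C5 to the phosphono lactone | C=C(C)[C@@H]1CC(O[Si](C)(C)C(C)(C)C)=C(C(=O)OC)[C@@H](C(=O)[C@@H]2[C@@H]3C(P(=O)(OCC)OCC)C(=O)O[C@@H]3C[C@]2(C)O[Si](CC)(CC)CC)[C@H]1C=O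
F5 | step 8 | lactol: methyl 5-[(3aS,4R,5S,6aR)-2,5-dihydroxy-5-methylhexahydro-2H-cyclopenta[b]furan-4-yl]-2-methylfuran-3-carboxylate (C2 epimers) | Cc1oc(cc1C(=O)OC)[C@@H]2[C@@H]3CC(O)O[C@@H]3C[C@]2(C)O
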